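Numbering: ring A = cyclohexene C1(C15H3)–C14(OAc)–C13–C12=C11(C20H3)–C10. Ring B = ten-membered ring C1–C2(O-isovaleryl)–C3–C4–C5(OH, C16H3)–C6=C7–C8–C9–C10. Ring C = butenolide C7–C8=C17(C18H3)–C19(=O)–O.
Cuts: first C6=C7 (opens ring B), then the two esters and C8–C9 (removes ring C), then C1–C10 together with C11–C12 (ring A taken apart in one retro-[4+2]).
Enabling feature: in ring A the C14 oxygen lies 1,3 to C12, and O2 on the C1 side chain can reach C12. C12=C13–C14(OSi)=C1 tied by O2–C2 is therefore a 4-silyloxy-2H-pyran, an s-cis-locked diene with two donors. C9–C10=C11(C20) is citraconic anhydride, whose second carboxyl is a traceless activator.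
Forward: hetero-Diels–Alder pyranone → 2H-pyran → Diels–Alder reaction to a 2-oxabicyclo[2.2.2]octene (ring A made). A decarboxylative fragmentation then cuts the helper bond O2–C12, expels the helper carboxyl as CO2 and leaves C11=C12. Ring C is joined at C8–C9, and ring B is closed last at C6=C7.
Stereochemistry: C5 comes from (R)-2-methylglycidol and C2 from the catalyst of the hetero-Diels–Alder step. C1 and C10 come from C2 through the facial and endo selectivity of the key step. C14 comes from C2 through the Evans–Tishchenko reduction, which also places the isovalerate. The C6=C7 geometry is set by ring B.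

Key step: step 8

Assumption: the sense of induction of Ti(OiPr)4/(R)-BINOL with the aliphatic aldehyde 4 is taken by analogy with simple alkanals (2S product). (S)-BINOL would be used if the opposite sense applied.

Step 1
Reactants: 1 (R)-2-methylglycidol
Product: 2 (2S)-2-methylhex-5-ene-1,2-diol
Conditions: allylMgBr (3 equiv), CuI (10 mol %), THF, −30 to 0 °C; aq NH4Cl
Reagents that add atoms: allylmagnesium bromide C=CC[Mg]Br
Why: Copper-catalysed Grignard opening of a 2,2-disubstituted epoxide proceeds by SN2 attack at the unsubstituted CH2 (future C4), so the C5 stereocentre of 1 is carried over untouched.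

Step 2
Reactants: 2 (2S)-2-methylhex-5-ene-1,2-diol
Product: 3 (4S)-4-(but-3-enyl)-2,2,4-trimethyl-1,3-dioxolane
Conditions: Me2C(OMe)2, PPTS (cat.), CH2Cl2, rt
Reagents that add atoms: 2,2-dimethoxypropane COC(C)(C)OC
Why: Acid-catalysed transketalisation closes the five-membered acetonide, which masks O5 and O6 together until step 17.

Step 3
Reactants: 3 (4S)-4-(but-3-enyl)-2,2,4-trimethyl-1,3-dioxolane
Product: 4 3-[(4S)-2,2,4-trimethyl-1,3-dioxolan-4-yl]propanal (C2–C6 fragment)
Conditions: O3, CH2Cl2, −78 °C; PPh3, −78 °C to rt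
Reagents that add atoms: ozone [O-][O+]=O
Why: Ozonolysis with reductive work-up cleaves the only alkene to the C2 aldehyde, and the ketal is inert.

Step 4
Reactants: 5 (E)-4-methoxybut-3-en-2-one
Product: 6 (E)-1-methoxypent-1-en-3-one
Conditions: LiN(iPr)2, THF, −78 °C; MeI, −78 to −20 °C
Reagents that add atoms: iodomethane CI
Why: Kinetic enolate alkylation at the only enolisable position of the vinylogous ester adds the carbon that becomes C15.

Step 5
Reactants: 6 (E)-1-methoxypent-1-en-3-one
Product: 7 (1E,3Z)-1-methoxy-3-(trimethylsilyloxy)penta-1,3-diene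
Conditions: Me3SiOTf, Et3N, Et2O, 0 °C
Reagents that add atoms: trimethylsilyl triflate C[Si](C)(C)OS(=O)(=O)C(F)(F)F
Why: Soft enolisation (silyl enol ether formation) gives the 1-alkoxy-3-silyloxy diene, and its C3=C4 geometry does not matter because C1 becomes sp2 again in step 7.

Step 6
Reactants: 4 3-[(4S)-2,2,4-trimethyl-1,3-dioxolan-4-yl]propanal; 7 (1E,3Z)-1-methoxy-3-(trimethylsilyloxy)penta-1,3-diene
Product: 9 (2S)-3-methyl-2-substituted 2,3-dihydro-4H-pyran-4-one (C1 epimers), via cycloadduct 8 (not isolated)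
Conditions: Ti(OiPr)4 (10 mol %), (R)-BINOL (20 mol %), 4 Å MS, Et2O, −20 °C; then CF3CO2H (cat.), CH2Cl2, 0 °C
Reagents that add atoms: none
Why: The catalyst-controlled hetero-Diels–Alder reaction (Mukaiyama aldol–cyclisation pathway) forms C1–C2 and the helper bond O2–C12 and sets C2 through the chiral titanium–BINOL pocket, and acid then eliminates MeOSiMe3 to the pyranone.

Step 7
Reactants: 9 (2S)-3-methyl-2-substituted 2,3-dihydro-4H-pyran-4-one
Product: 10 (2S)-4-(tert-butyldimethylsilyloxy)-3-methyl-2-substituted 2H-pyran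
Conditions: tBuMe2SiOTf, Et3N, Et2O, −20 to 0 °C; cold work-up, used at once
Reagents that add atoms: tert-butyldimethylsilyl triflate CC(C)(C)[Si](C)(C)OS(=O)(=O)C(F)(F)F
Why: Soft enolisation can only remove the C1–H (C13 is vinylic), so silyl enol ether formation gives the cyclic diene C12=C13–C14(OSi)=C1 and erases the C1 epimer mixture.

Step 8
Reactants: 10 (2S)-4-(tert-butyldimethylsilyloxy)-3-methyl-2-substituted 2H-pyran; 11 citraconic anhydride
Product: 12 endo 2-oxabicyclo[2.2.2]oct-5-ene anhydride adduct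
Conditions: toluene, BHT (trace), 0 °C to rt
Reagents that add atoms: none
Why: A concerted but asynchronous normal-electron-demand [4+2] cycloaddition joins the s-cis-locked diene C12=C13–C14=C1 of 10 to C10=C11 of 11, with the C1–C10 bond leading and C11–C12 following in the same event. The closest known reactions are Diels–Alder additions of 1-alkoxy-3-silyloxy dienes and of 2H-pyrans to maleic-type anhydrides, which give 2-oxabicyclo[2.2.2]octenes. The step closes ring A by suprafacial 4π+2π ring closure and at the same time builds the temporary oxa-bridged bicycle, in which O2–C12 and the carboxyl on C11 are helpers removed in step 9. C1 and C12 are set because the anhydride adds to the pyran face anti to the C3 side chain on C2, and C10 and C11 are set by the endo orientation, which places both carbonyls under C13=C14 so that C9 ends up trans to C2 and cis to C15. Regiochemistry is secured twice: the donor-activated but crowded terminus C1 bonds to the unsubstituted, methacryloyl-type β-carbon (C10), and the methyl-bearing carbon (C11) goes to the unhindered C12. The reversible electrocyclic opening of the 2H-pyran to a dienal has to be outrun, which the very reactive anhydride at or below room temperature should do.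

Step 9
Reactants: 12 endo 2-oxabicyclo[2.2.2]oct-5-ene anhydride adduct
Product: 15 cyclohexa-1,3-diene C9 carboxylic acid (14-OTBS dienol ether; 2-OTES), via dipotassium dicarboxylate 13 (not isolated), via triethylsilyl ester 14 (not isolated)
Conditions: KOSiMe3 (2.1 equiv), THF, 0 °C; solvent switch to CH2Cl2; Et3SiOTf (2.5 equiv), 2,6-lutidine, −78 to 0 °C; aq NaH2PO4 work-up
Reagents that add atoms: potassium trimethylsilanolate C[Si](C)(C)[O-].[K+]; triethylsilyl triflate CC[Si](CC)(CC)OS(=O)(=O)C(F)(F)F
Why: Proposed new method: anhydrous opening of the anhydride gives the dicarboxylate; silylation of the bridge oxygen O2 makes it a nucleofuge on C12, which is allylic to the silyl enol ether (Ferrier-type ionisation), and the endo carboxylate on C11 lies antiperiplanar to C12–O2, so CO2 should leave in a Grob-type decarboxylative fragmentation that forms C11=C12, frees O2 as its silyl ether and keeps the enol silane and the C1, C2 and C10 centres; the closest known reaction types are the decarboxylative Grob elimination of β-sulfonyloxy acids and the Lewis-acid ionisation of allylic C–O bonds next to enol ethers.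

Step 10
Reactants: 15 cyclohexa-1,3-diene C9 carboxylic acid
Product: 16 C9 primary alcohol
Conditions: LiAlH4, Et2O, 0 °C to rt; Fieser work-up
Reagents that add atoms: none
Why: Hydride reduction of the only carbonyl group brings C9 to the CH2 level, while C14 stays masked as the silyl dienol ether.

Step 11
Reactants: 16 C9 primary alcohol
Product: 18 C9 primary iodide, via mesylate 17 (not isolated)
Conditions: MsCl, Et3N, CH2Cl2, −20 °C; then NaI, NaHCO3, 2-butanone, 70 °C
Reagents that add atoms: methanesulfonyl chloride CS(=O)(=O)Cl (in 17 only); sodium iodide [Na+].[I-]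
Why: Sulfonylation followed by Finkelstein-type SN2 displacement avoids electrophilic iodine, which would attack the dienol ether.

Step 12
Reactants: 19 3-methyltetronic acid
Product: 20 4-bromo-3-methylfuran-2(5H)-one
Conditions: (COBr)2, DMF (cat.), CH2Cl2, 0 °C to rt
Reagents that add atoms: oxalyl bromide O=C(Br)C(=O)Br
Why: Vilsmeier-type bromodehydroxylation of the vinylogous acid gives the β-bromobutenolide, the ring C building block.

Step 13
Reactants: 18 C9 primary iodide; 20 4-bromo-3-methylfuran-2(5H)-one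
Product: 22 C8–C9 coupled butenolide, via alkylzinc iodide 21 (not isolated)
Conditions: Zn dust, LiCl, THF, 40 °C; then 20, Pd(OAc)2 (3 mol %), SPhos (6 mol %), THF, rt
Reagents that add atoms: zinc [Zn] (in 21 only)
Why: Negishi sp3–sp2 coupling of a primary alkylzinc with a β-bromo enoate forms C8–C9 under neutral conditions that spare the silyl ethers, the ketal and the lactone.

Step 14
Reactants: 22 C8–C9 coupled butenolide
Product: 23 β-hydroxy β,γ-enone (C14 ketone; C2–OH; C11=C12)
Conditions: HF·pyridine, excess pyridine, THF, 0 °C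
Reagents that add atoms: none
Why: Fluoride desilylation frees O2 and the dienol, whose kinetic α-protonation at C13 should give the deconjugated ketone, as in the mild hydrolysis of extended dienol ethers.

Step 15
Reactants: 23 β-hydroxy β,γ-enone
Product: 24 C2 isovalerate with free (14S)-alcohol
Conditions: SmI2 (0.3 equiv, premixed with the aldehyde), isovaleraldehyde (6 equiv), THF, −10 °C
Reagents that add atoms: isovaleraldehyde CC(C)CC=O
Why: In the Evans–Tishchenko reaction the C2 hemiacetal bound to trivalent samarium delivers hydride to C14 through a chair-like six-membered transition state, which should give the 1,3-anti diol array (14S) and leave the isovalerate on O2.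

Step 16
Reactants: 24 C2 isovalerate with free (14S)-alcohol
Product: 25 C14 acetate
Conditions: Ac2O, DMAP, pyridine, CH2Cl2, rt
Reagents that add atoms: acetic anhydride CC(=O)OC(C)=O
Why: DMAP-catalysed acylation caps the hindered C14 alcohol at once, which also forestalls 1,3-acyl migration.

Step 17
Reactants: 25 C14 acetate
Product: 26 C5,C6 diol
Conditions: AcOH/H2O (4:1), 40 °C
Reagents that add atoms: none
Why: Mild acid hydrolysis removes the terminal acetonide, while the esters, the butenolide and the isolated trisubstituted alkene are stable.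

Step 18
Reactants: 26 C5,C6 diol
Product: 27 C6 α-hydroxy aldehyde
Conditions: TEMPO (10 mol %), PhI(OAc)2, CH2Cl2, rt
Reagents that add atoms: none
Why: Oxoammonium oxidation is selective for the primary alcohol and cannot touch the tertiary C5 carbinol.

Step 19
Reactants: 27 C6 α-hydroxy aldehyde
Product: 31 target CNP0208239.1, via silyloxyfuran 28 (not isolated), via macrocyclic aldol silyl ether 29 (not isolated), via 5-O-trimethylsilyl ether 30 (not isolated)
Conditions: Me3SiOTf (4 equiv), Et3N, CH2Cl2 (1 mM), −78 to 0 °C; DBU, 0 °C to rt; then citric acid, MeOH/THF, rt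
Reagents that add atoms: trimethylsilyl triflate C[Si](C)(C)OS(=O)(=O)C(F)(F)F (in 28 to 30 only)
Why: A vinylogous Mukaiyama aldol addition of the in situ formed 2-silyloxyfuran (C7) to the non-enolisable C6 aldehyde under high dilution closes ring B, DBU then expels silanolate by E1cB through the planar furanolate to the olefin that ring B is expected to favour, with C5 and C8 cis (6E), and mild acid frees O5.

Compound list
1 | (R)-2-methylglycidol | C[C@@]1(CO)CO1 | starting material
2 | (2S)-2-methylhex-5-ene-1,2-diol | C=CCC[C@](C)(O)CO | intermediate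
3 | (4S)-4-(but-3-enyl)-2,2,4-trimethyl-1,3-dioxolane | C=CCC[C@@]1(C)COC(C)(C)O1 | intermediate
4 | 3-[(4S)-2,2,4-trimethyl-1,3-dioxolan-4-yl]propanal | O=CCC[C@@]1(C)COC(C)(C)O1 | intermediate
5 | (E)-4-methoxybut-3-en-2-one | CC(=O)/C=C/OC | starting material
6 | (E)-1-methoxypent-1-en-3-one | CCC(=O)/C=C/OC | intermediate
7 | (1E,3Z)-1-methoxy-3-(trimethylsilyloxy)penta-1,3-diene | CO/C=C/C(=C/C)O[Si](C)(C)C | intermediate
8 | hetero-Diels–Alder cycloadduct (2-methoxy-4-silyloxy dihydropyran; C1 and C12 unassigned) | COC1C=C(O[Si](C)(C)C)C(C)[C@H](CC[C@@]2(C)COC(C)(C)O2)O1 | intermediate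
9 | (2S)-3-methyl-2-{2-[(4S)-2,2,4-trimethyl-1,3-dioxolan-4-yl]ethyl}-2,3-dihydro-4H-pyran-4-one (C1 epimers) | CC1C(=O)C=CO[C@H]1CC[C@@]2(C)COC(C)(C)O2 | intermediate
10 | (2S)-4-(tert-butyldimethylsilyloxy)-3-methyl-2-{2-[(4S)-2,2,4-trimethyl-1,3-dioxolan-4-yl]ethyl}-2H-pyran | CC1=C(O[Si](C)(C)C(C)(C)C)C=CO[C@H]1CC[C@@]2(C)COC(C)(C)O2 | intermediate
11 | citraconic anhydride | CC1=CC(=O)OC1=O | starting material
12 | endo 2-oxabicyclo[2.2.2]oct-5-ene anhydride adduct (bridgeheads C1 and C12; bridges O2–C2, C13=C14, C10–C11) | C[C@]12[C@H](CC[C@@]4(C)COC(C)(C)O4)O[C@H](C=C1O[Si](C)(C)C(C)(C)C)[C@]3(C)C(=O)OC(=O)[C@H]23 | intermediate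
13 | dipotassium dicarboxylate of 12 | C[C@]12[C@H](CC[C@@]3(C)COC(C)(C)O3)O[C@H](C=C1O[Si](C)(C)C(C)(C)C)[C@](C)(C([O-])=O)[C@@H]2C([O-])=O.[K+].[K+] | intermediate
14 | triethylsilyl ester of 15 | CC1=CC=C(O[Si](C)(C)C(C)(C)C)[C@](C)([C@@H](O[Si](CC)(CC)CC)CC[C@@]2(C)COC(C)(C)O2)[C@H]1C(=O)O[Si](CC)(CC)CC | intermediate
15 | cyclohexa-1,3-diene C9 carboxylic acid (C1, C2, C5, C10 as in the target) | CC1=CC=C(O[Si](C)(C)C(C)(C)C)[C@](C)([C@@H](O[Si](CC)(CC)CC)CC[C@@]2(C)COC(C)(C)O2)[C@H]1C(O)=O | intermediate
16 | C9 primary alcohol | CC1=CC=C(O[Si](C)(C)C(C)(C)C)[C@](C)([C@@H](O[Si](CC)(CC)CC)CC[C@@]2(C)COC(C)(C)O2)[C@H]1CO | intermediate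
17 | C9 mesylate | CC1=CC=C(O[Si](C)(C)C(C)(C)C)[C@](C)([C@@H](O[Si](CC)(CC)CC)CC[C@@]2(C)COC(C)(C)O2)[C@H]1COS(C)(=O)=O | intermediate
18 | C9 primary iodide | CC1=CC=C(O[Si](C)(C)C(C)(C)C)[C@](C)([C@@H](O[Si](CC)(CC)CC)CC[C@@]2(C)COC(C)(C)O2)[C@H]1CI | intermediate
19 | 3-methyltetronic acid | CC1=C(O)COC1=O | starting material
20 | 4-bromo-3-methylfuran-2(5H)-one | CC1=C(Br)COC1=O | intermediate
21 | C9 alkylzinc iodide | CC1=CC=C(O[Si](C)(C)C(C)(C)C)[C@](C)([C@@H](O[Si](CC)(CC)CC)CC[C@@]2(C)COC(C)(C)O2)[C@H]1C[Zn]I | intermediate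
22 | C8–C9 coupled butenolide (silyl dienol ether) | CC1=CC=C(O[Si](C)(C)C(C)(C)C)[C@](C)([C@@H](O[Si](CC)(CC)CC)CC[C@@]2(C)COC(C)(C)O2)[C@H]1CC3=C(C)C(=O)OC3 | intermediate
23 | β-hydroxy β,γ-enone | CC1=CCC(=O)[C@](C)([C@@H](O)CC[C@@]2(C)COC(C)(C)O2)[C@H]1CC3=C(C)C(=O)OC3 | intermediate
24 | C2 isovalerate with free (14S)-alcohol | CC1=CC[C@H](O)[C@](C)([C@@H](OC(=O)CC(C)C)CC[C@@]2(C)COC(C)(C)O2)[C@H]1CC3=C(C)C(=O)OC3 | intermediate
25 | C14 acetate | CC1=CC[C@H](OC(C)=O)[C@](C)([C@@H](OC(=O)CC(C)C)CC[C@@]2(C)COC(C)(C)O2)[C@H]1CC3=C(C)C(=O)OC3 | intermediate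
26 | C5,C6 diol | CC1=CC[C@H](OC(C)=O)[C@](C)([C@@H](OC(=O)CC(C)C)CC[C@](C)(O)CO)[C@H]1CC2=C(C)C(=O)OC2 | intermediate
27 | C6 α-hydroxy aldehyde | CC1=CC[C@H](OC(C)=O)[C@](C)([C@@H](OC(=O)CC(C)C)CC[C@](C)(O)C=O)[C@H]1CC2=C(C)C(=O)OC2 | intermediate
28 | 2-silyloxyfuran, 5-O-TMS aldehyde | CC1=CC[C@H](OC(C)=O)[C@](C)([C@@H](OC(=O)CC(C)C)CC[C@](C)(O[Si](C)(C)C)C=O)[C@H]1Cc2coc(O[Si](C)(C)C)c2C | intermediate
29 | macrocyclic aldol silyl ether (C6 and C7 unassigned) | CC(=O)O[C@H]1CC=C(C)[C@@H]2CC3=C(C)C(=O)OC3C(O[Si](C)(C)C)[C@@](C)(O[Si](C)(C)C)CC[C@H](OC(=O)CC(C)C)[C@@]12C | intermediate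
30 | 5-O-trimethylsilyl ether of the target | CC(=O)O[C@H]1CC=C(C)[C@@H]2CC3=C(C)C(=O)O/C3=C/[C@@](C)(O[Si](C)(C)C)CC[C@H](OC(=O)CC(C)C)[C@@]12C | intermediate
31 | CNP0208239.1 | CC(=O)O[C@H]1CC=C(C)[C@@H]2CC3=C(C)C(=O)O/C3=C/[C@@](C)(O)CC[C@H](OC(=O)CC(C)C)[C@@]12C | target

Total step count: 19. Longest linear sequence: 16 steps (1–3, 6–11, 13–19).

Steps most likely to fail

1. Step 9. The ionisation may run ahead of the loss of CO2. That would bring loss of the enol silyl group, capture of the allyl cation by the C9 carboxylate, or scrambling of the diene. The fallback uses only known reaction types and sets out from 12.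
- Bu4NF/AcOH removes the enol silyl group and gives the bicyclic keto anhydride F1.
- Aqueous LiOH hydrolyses the anhydride and opens the β-alkoxy ketone by E1cB (retro-oxa-Michael) to the enone diacid F2.
- After acidification, warming in toluene decarboxylates this vinylogous β-keto acid to the hydroxy enone acid F3. Its double-bond isomers are of no consequence.
- Et3SiOTf/2,6-lutidine gives the bis(triethylsilyl) derivative F4.
- tBuMe2SiOTf/Et3N can deprotonate only at C11 or C13, because C1 is quaternary, and so converges on the extended silyl dienol ether. The route is rejoined at 14, and work-up gives 15.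

2. Step 8. Electrocyclic opening of the pyran, slow bond formation at the crowded C1 terminus, or erosion of endo and facial selectivity may lower the throughput. The fallback replaces the pericyclic event by an anionic Michael–Michael sequence and sets out from 9.
- LiN(SiMe3)2 (THF, −78 °C) forms the C1 enolate, which adds to the unsubstituted carbon of dimethyl citraconate.
- The resulting ester enolate closes onto C12 of the vinylogous ester and gives the bicyclic keto diester F5.
- KN(SiMe3)2/tBuMe2SiCl enolises toward C13, the only possible side, and gives the silyl enol ether diester F6.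
- Excess KOSiMe3 cleaves both methyl esters, and the route is rejoined at 13.

3. Step 19. Oligomerisation in place of ring closure, retro-aldol reversal, or elimination to the wrong olefin geometry may intervene. The fallback makes the ring closure irreversible with a metal-templated Barbier reaction and sets out from 27.
- 27 is converted as above into 28, which is quenched at −78 °C with N-bromosuccinimide to the 7-bromobutenolide F7.
- CrCl2 in THF under high dilution forms an allyl species of trivalent chromium (Nozaki–Hiyama-type closure). It adds to the C6 aldehyde and gives the macrocyclic hydroxy lactone F8.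
- MsCl/Et3N gives the C6 mesylate F9.
- DBU eliminates it, and the route is rejoined at 30.

Further compounds
F1 | step 9 | bicyclic keto anhydride | C[C@]12[C@H](CC[C@@]4(C)COC(C)(C)O4)O[C@H](CC1=O)[C@]3(C)C(=O)OC(=O)[C@H]23
F2 | step 9 | enone diacid | C[C@]1(C(O)=O)C=CC(=O)[C@](C)([C@@H](O)CC[C@@]2(C)COC(C)(C)O2)[C@H]1C(O)=O
F3 | step 9 | hydroxy enone acid (C11 unassigned; with its β,γ isomer) | CC1C=CC(=O)[C@](C)([C@@H](O)CC[C@@]2(C)COC(C)(C)O2)[C@H]1C(O)=O
F4 | step 9 | bis(triethylsilyl) derivative of F3 | CC1C=CC(=O)[C@](C)([C@@H](O[Si](CC)(CC)CC)CC[C@@]2(C)COC(C)(C)O2)[C@H]1C(=O)O[Si](CC)(CC)CC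
F5 | step 8 | bicyclic keto diester | C[C@]12[C@H](CC[C@@]3(C)COC(C)(C)O3)O[C@H](CC1=O)[C@](C)(C(=O)OC)[C@@H]2C(=O)OC
F6 | step 8 | silyl enol ether diester | C[C@]12[C@H](CC[C@@]3(C)COC(C)(C)O3)O[C@H](C=C1O[Si](C)(C)C(C)(C)C)[C@](C)(C(=O)OC)[C@@H]2C(=O)OC
F7 | step 19 | 7-bromobutenolide aldehyde | CC1=CC[C@H](OC(C)=O)[C@](C)([C@@H](OC(=O)CC(C)C)CC[C@](C)(O[Si](C)(C)C)C=O)[C@H]1CC2=C(C)C(=O)OC2Br
F8 | step 19 | macrocyclic hydroxy lactone (C6 and C7 unassigned) | CC(=O)O[C@H]1CC=C(C)[C@@H]2CC3=C(C)C(=O)OC3C(O)[C@@](C)(O[Si](C)(C)C)CC[C@H](OC(=O)CC(C)C)[C@@]12C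
F9 | step 19 | C6 mesylate | CC(=O)O[C@H]1CC=C(C)[C@@H]2CC3=C(C)C(=O)OC3C(OS(C)(=O)=O)[C@@](C)(O[Si](C)(C)C)CC[C@H](OC(=O)CC(C)C)[C@@]12C
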